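The route joins two intact, benzyl-protected flavones (from acacetin and apigenin) at C3–C3'' by a Negishi coupling and postpones all stereochemistry to the end. In the target, H-2 and H-3 are cis in each ring C, and both halves have the same handedness (2S,3S,2''S,3''S). That pattern results when H2 is delivered syn to one enantioface of C2=C3 and to the like face of C2''=C3''. One catalyst-controlled double hydrogenation of the fully unsaturated pentabenzyl 3,3''-biflavone should therefore create all four stereocentres in a single operation. The precursor has no stereocentre, only a hindered C3–C3'' axis, and its two chromone C=C bonds are its only olefins.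

Key step: step 6

Remark on the target: the SMILES reads as 2S,3S,2''S,3''S with the C2 aryl group and the C3 substituent cis in each ring C (H-2/H-3 cis). This is the less stable arrangement next to a ketone, so no acid, base or heating is used after step 6.

Remark on the precursor: the 3,3''-biflavone 11 is not planar. C3–C3'' is an axis flanked by two aryl groups and two carbonyls, so 11 forms as a racemic pair of atropisomers, which step 6 has to cope with.

Assumption: the (R,R)-imidazolinium salt is taken as the ligand enantiomer that directs H2 to the faces giving 2S and 2''S; if the sense proves opposite, the (S,S)-salt is used instead.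

Step 1
Reactants: 1 acacetin
Product: 2 di-O-benzylacacetin
Conditions: BnBr (3 equiv), K2CO3, Bu4NI (cat.), DMF, 80 °C
Reagents that add atoms: benzyl bromide, BrCc1ccccc1
Why: Williamson ether synthesis, in which the 7-OH is alkylated readily and the hydrogen-bonded 5-OH follows in hot DMF with excess bromide and iodide catalysis, leaving no acidic O–H for the organometallic steps.

Step 2
Reactants: 2 di-O-benzylacacetin
Product: 4 di-O-benzyl-3-iodoacacetin, via lithiated diether 3 (not isolated)
Conditions: LiN(iPr)2, THF, −78 °C; then I2 (THF), −78 °C → 0 °C
Reagents that add atoms: iodine, [I][I]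
Why: Deprotonative lithiation followed by iodinolysis: C3–H, an sp2 C–H next to the C4 carbonyl that also guides the amide base, is removed at −78 °C, where the 3-lithioflavone neither opens ring C nor attacks a benzyl ether, and I2 traps it at C3, whereas an electrophilic iodinating agent would be expected to attack C6 or C8 of the electron-rich ring A.

Step 3
Reactants: 5 apigenin
Product: 6 tri-O-benzylapigenin
Conditions: BnBr (4.5 equiv), K2CO3, Bu4NI (cat.), DMF, 80 °C
Reagents that add atoms: benzyl bromide, BrCc1ccccc1
Why: Williamson ether synthesis as in step 1, now on three phenols, the 4'- and 7-OH reacting fast and the chelated 5-OH last.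

Step 4
Reactants: 6 tri-O-benzylapigenin
Product: 8 tri-O-benzyl-3-iodoapigenin, via lithiated triether 7 (not isolated)
Conditions: LiN(iPr)2, THF, −78 °C; then I2 (THF), −78 °C → 0 °C
Reagents that add atoms: iodine, [I][I]
Why: Deprotonative lithiation and iodinolysis at C3 exactly as in step 2, the third benzyl ether being inert to LiN(iPr)2 at −78 °C.

Step 5
Reactants: 8 tri-O-benzyl-3-iodoapigenin; 4 di-O-benzyl-3-iodoacacetin
Product: 11 pentabenzyl 3,3''-biflavone, via flavonylmagnesium chloride 9 (not isolated), via flavonylzinc chloride 10 (not isolated)
Conditions: 8, iPrMgCl·LiCl, THF, −40 °C; ZnCl2 (THF), −40 °C → rt; then 4, Pd2(dba)3 (2.5 mol%), RuPhos (10 mol%), THF, 60 °C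
Reagents that add atoms: none
Why: Iodine–magnesium exchange at the α-iodoenone carbon is fast at −40 °C, immediate transmetalation to zinc gives a C3 nucleophile (fragment 2) that no longer opens ring C, and a Negishi cross-coupling with a bulky dialkylbiarylphosphine–palladium catalyst, the catalyst type used for doubly ortho-flanked sp2–sp2 bonds, joins it to the activated 3-iodochromone 4 (fragment 1) to form C3–C3''.

Step 6
Reactants: 11 pentabenzyl 3,3''-biflavone
Product: 13 pentabenzyl (2S,3S,2''S,3''S)-cis,cis-3,3''-biflavanone, via over-reduced bis-carbinol 12 (not isolated)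
Conditions: Ru(cod)(2-methylallyl)2 (10 mol%), (R,R)-1,3-bis[1-(1-naphthyl)ethyl]imidazolinium BF4 (20 mol%), KOtBu (20 mol%), hexane, 70 °C (catalyst formation); then 11, toluene, H2 (100 bar), 40 °C; filter (SiO2); Dess–Martin periodinane, NaHCO3 (buffer), CH2Cl2, 0 °C → rt
Reagents that add atoms: none
Why: Proposed new method: a divalent ruthenium hydride bearing the chiral carbene binds one face of C2=C3, inserts it, and H2 cleaves the resulting Ru–C bond with retention, so both hydrogens arrive on the same face and H-2 and H-3 end up cis; the same sequence then takes place at C2''=C3''. The closest known reaction type is the asymmetric hydrogenation of flavones and chromones with ruthenium–carbene catalysts of this kind, which saturates the trisubstituted chromone C=C bond enantioselectively and tends to go on to the C4 carbinol, alongside syn-hydrogenation of 3-substituted chromones on palladium; a tetrasubstituted C=C bond flanked by a second chromone has not been shown. No ring is closed and no C–C bond is formed, the two pyranone rings C merely become chromanone rings. C2 and C2'' are set as S by the enantioface that the ligand selects and C3 and C3'' follow as S from the syn delivery, so one catalyst reading two nearly identical rings should favour the homochiral 2S,3S,2''S,3''S product, an error at one ring showing up as a separable heterochiral diastereomer and thereby raising the enantiomeric purity of the homochiral one. The step needs the same facial sense at both rings and reaction at the chromone C=C bonds alone: these are the only olefins, the benzyl ethers mask the chelating 5-OH groups, and the C3–C3'' axis matters only for the first addition, in which the atropisomer whose open face (the one next to the partner's C4 carbonyl, not its C2 aryl group) is the face the catalyst prefers reacts while the other either equilibrates by rotation or is recovered and racemised by heating, since after the first addition the axis is a freely rotating sp3–sp2 bond. The C4 and C4'' ketones are allowed to reduce on to the carbinols 12 (or any keto-alcohol short of it), which keeps C3 and C3'' from enolising during the run, and buffered Dess–Martin oxidation of the crude returns both ketones without touching the α-stereocentres.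

Step 7
Reactants: 13 pentabenzyl (2S,3S,2''S,3''S)-cis,cis-3,3''-biflavanone
Product: 14 sikokianin A
Conditions: H2 (1 atm), Pd/C (10%), EtOAc–THF, rt
Reagents that add atoms: none
Why: Catalytic hydrogenolysis of the five benzyl aryl ethers on Pd/C under neutral conditions at room temperature should leave the aryl methyl ether, the two aryl ketones (chelated once 5-OH and 5''-OH are free) and, with no acid or base present, the epimerisable cis centres C3 and C3'' untouched.

Compound list
1 | acacetin (5,7-dihydroxy-4'-methoxyflavone) | COc1ccc(-c2cc(=O)c3c(O)cc(O)cc3o2)cc1 | starting material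
2 | di-O-benzylacacetin (5,7-bis(benzyloxy)-4'-methoxyflavone) | COc1ccc(-c2cc(=O)c3c(OCc4ccccc4)cc(OCc4ccccc4)cc3o2)cc1 | intermediate
3 | lithiated diether: 5,7-bis(benzyloxy)-4'-methoxyflavon-3-yllithium, formed in the flask and trapped at once | COc1ccc(-c2oc3cc(OCc4ccccc4)cc(OCc4ccccc4)c3c(=O)c2[Li])cc1 | intermediate
4 | di-O-benzyl-3-iodoacacetin (5,7-bis(benzyloxy)-3-iodo-4'-methoxyflavone; fragment 1) | COc1ccc(-c2oc3cc(OCc4ccccc4)cc(OCc4ccccc4)c3c(=O)c2I)cc1 | intermediate
5 | apigenin (5,7,4'-trihydroxyflavone) | Oc1ccc(-c2cc(=O)c3c(O)cc(O)cc3o2)cc1 | starting material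
6 | tri-O-benzylapigenin (5,7,4'-tris(benzyloxy)flavone) | O=c1cc(-c2ccc(OCc3ccccc3)cc2)oc2cc(OCc3ccccc3)cc(OCc3ccccc3)c12 | intermediate
7 | lithiated triether: 5,7,4'-tris(benzyloxy)flavon-3-yllithium, formed in the flask and trapped at once | O=c1c([Li])c(-c2ccc(OCc3ccccc3)cc2)oc2cc(OCc3ccccc3)cc(OCc3ccccc3)c12 | intermediate
8 | tri-O-benzyl-3-iodoapigenin (5,7,4'-tris(benzyloxy)-3-iodoflavone) | O=c1c(I)c(-c2ccc(OCc3ccccc3)cc2)oc2cc(OCc3ccccc3)cc(OCc3ccccc3)c12 | intermediate
9 | flavonylmagnesium chloride: 5,7,4'-tris(benzyloxy)flavon-3-ylmagnesium chloride, formed in the flask | O=c1c([Mg]Cl)c(-c2ccc(OCc3ccccc3)cc2)oc2cc(OCc3ccccc3)cc(OCc3ccccc3)c12 | intermediate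
10 | flavonylzinc chloride: 5,7,4'-tris(benzyloxy)flavon-3-ylzinc chloride (fragment 2), formed in the flask | O=c1c([Zn]Cl)c(-c2ccc(OCc3ccccc3)cc2)oc2cc(OCc3ccccc3)cc(OCc3ccccc3)c12 | intermediate
11 | pentabenzyl 3,3''-biflavone: 5,7,5'',7'',4'''-pentakis(benzyloxy)-4'-methoxy-3,3''-biflavone (no stereocentre; racemic pair of atropisomers about C3–C3'') | COc1ccc(-c2oc3cc(OCc4ccccc4)cc(OCc4ccccc4)c3c(=O)c2-c2c(-c3ccc(OCc4ccccc4)cc3)oc3cc(OCc4ccccc4)cc(OCc4ccccc4)c3c2=O)cc1 | intermediate
12 | over-reduced bis-carbinol: pentabenzyl 3,3''-biflavan-4,4''-diol with C2, C3, C2'', C3'' arranged as in 13 (H-2/H-3 and H-2''/H-3'' cis), C4 and C4'' configuration not controlled, formed in the flask | COc1ccc([C@H]2Oc3cc(OCc4ccccc4)cc(OCc4ccccc4)c3C(O)[C@H]2[C@@H]2C(O)c3c(OCc4ccccc4)cc(OCc4ccccc4)cc3O[C@@H]2c2ccc(OCc3ccccc3)cc2)cc1 | intermediate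
13 | pentabenzyl (2S,3S,2''S,3''S)-cis,cis-3,3''-biflavanone: (2S,3S,2''S,3''S)-5,7,5'',7'',4'''-pentakis(benzyloxy)-4'-methoxy-3,3''-biflavanone (H-2/H-3 cis, H-2''/H-3'' cis) | COc1ccc([C@H]2Oc3cc(OCc4ccccc4)cc(OCc4ccccc4)c3C(=O)[C@H]2[C@@H]2C(=O)c3c(OCc4ccccc4)cc(OCc4ccccc4)cc3O[C@@H]2c2ccc(OCc3ccccc3)cc2)cc1 | intermediate
14 | sikokianin A, (2S,3S,2''S,3''S) | COc1ccc([C@H]2Oc3cc(O)cc(O)c3C(=O)[C@H]2[C@@H]2C(=O)c3c(O)cc(O)cc3O[C@@H]2c2ccc(O)cc2)cc1 | target

Total step count: 7.
Longest linear sequence: 5 steps (steps 1, 2, 5, 6, 7; the apigenin branch, steps 3, 4, 5, 6, 7, is equally long).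

Steps most likely to fail

1. Step 6. The bulky chiral catalyst may fail to engage the tetrasubstituted, doubly flanked C=C bonds, or its facial preference may clash with the C3–C3'' axis of 11, so that conversion stalls or facial selectivity is poor. The fallback gives up catalyst control and uses known palladium chemistry. Starting from 11, hydrogenation over Pd/C (H2, 3–5 bar, EtOAc–THF, rt) would cleave the five benzyl ethers and add H2 syn to both chromone C=C bonds from the faces left open by the axis. This should give the racemic all-cis homochiral biflavanone, that is 14 together with the (2R,3R,2''R,3''R)-enantiomer of sikokianin A F1. A diastereomer arising from unlike faces, if present, would be removed on silica. Preparative HPLC on a chiral stationary phase (amylose tris(3,5-dimethylphenylcarbamate), neutral eluent) would then separate the enantiomers, and the route is rejoined at 14.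

2. Step 5. Transmetalation and reductive elimination at two C3 positions, each flanked by an aryl group and a carbonyl, may be slow, so that protodemetalation of the zinc reagent (which returns 6) and homocoupling take over. The fallback drops the organozinc altogether and couples the two electrophiles reductively. Starting from 4 and 8, a mixed Ullmann coupling (activated Cu powder, DMF, 120 °C) should give 11 as the cross product in a statistical mixture with the symmetrical dimers hexabenzyl 3,3''-biapigenin F2 and tetrabenzyl 3,3''-biacacetin F3. These differ from 11 by one methyl-for-benzyl exchange each and would be removed by chromatography. The route is rejoined at 11.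

3. Step 7. During a long hydrogenolysis the cis centres C3 and C3'' may epimerise by enolisation on the catalyst support, or ring C may be opened reductively at the benzylic C2–O1 bond. The fallback replaces reduction by Lewis-acid dealkylation. Starting from 13, BCl3 with pentamethylbenzene as cation scavenger (CH2Cl2, −78 °C, cold MeOH quench) should remove the five benzyl groups while the non-chelated aryl methyl ether survives at this temperature and the scavenger prevents C-benzylation of the rings A. The route is rejoined at 14 (no new compound on the way; entry F0).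

Further compounds
F1 | step 6 | (2R,3R,2''R,3''R)-enantiomer of sikokianin A, the second component of the racemate | COc1ccc([C@@H]2Oc3cc(O)cc(O)c3C(=O)[C@@H]2[C@H]2C(=O)c3c(O)cc(O)cc3O[C@H]2c2ccc(O)cc2)cc1
F2 | step 5 | hexabenzyl 3,3''-biapigenin (5,7,4',5'',7'',4'''-hexakis(benzyloxy)-3,3''-biflavone) | O=c1c(-c2c(-c3ccc(OCc4ccccc4)cc3)oc3cc(OCc4ccccc4)cc(OCc4ccccc4)c3c2=O)c(-c2ccc(OCc3ccccc3)cc2)oc2cc(OCc3ccccc3)cc(OCc3ccccc3)c12
F3 | step 5 | tetrabenzyl 3,3''-biacacetin (5,7,5'',7''-tetrakis(benzyloxy)-4',4'''-dimethoxy-3,3''-biflavone) | COc1ccc(-c2oc3cc(OCc4ccccc4)cc(OCc4ccccc4)c3c(=O)c2-c2c(-c3ccc(OC)cc3)oc3cc(OCc4ccccc4)cc(OCc4ccccc4)c3c2=O)cc1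
F0 | step 7 | none | none
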